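**Strategy.** The target is cut at C1–C5 and at C9–C10. The plan hinges on the position of C1: this methylated quaternary ring-fusion carbon is α to C10 (an aldehyde carbon before the seven-membered ring exists) and is joined to C5 through the C2–C3–C4 chain. The nucleophilic carbon of a C10=C1 silyl enol ether can therefore attack a gold-bound C5≡C6 alkyne. One operation closes the five-membered ring (C1–C5), sets C1 enantioselectively and fixes the C5=C6 geometry needed to close the seven-membered ring. The precursor is an acyclic triisopropylsilyl enol ether of single (E) geometry with a C4 dioxolane, the internal alkyne and a (Z)-vinyl iodide (C8=C9).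

Key step: step 11

Numbering and descriptors: the target's numbering is used throughout (five-membered ring C1–C5; seven-membered ring C1, C5–C10; methyl groups on C1 and C8); β is the face of the C1 methyl and α the opposite face. Bicyclic intermediates are named as hydroazulenes with this numbering.

The ligand enantiomer that delivers (S)-C1 from the (E)-enol ether is assigned by a test reaction.

Step 1
Reactants: 1 prop-2-yn-1-ol
Product: 3 (Z)-3-iodo-2-methylprop-2-en-1-ol, via alkenylmagnesium alkoxide 2 (not isolated)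
Conditions: MeMgBr (2.5 equiv), CuI (10 mol%), THF, −10 °C → rt; then I2, −40 °C → rt
Reagents that add atoms: methylmagnesium bromide C[Mg]Br; iodine II
Why: Copper-catalysed anti-carbomagnesiation of the propargylic alkoxide gives a five-membered magnesium chelate, so iodinolysis with retention should place iodine cis to the hydroxymethyl group and give the (Z)-iodide.

Step 2
Reactants: 3 (Z)-3-iodo-2-methylprop-2-en-1-ol
Product: 4 (Z)-3-bromo-1-iodo-2-methylprop-1-ene
Conditions: CBr4, PPh3, CH2Cl2, 0 °C
Reagents that add atoms: tetrabromomethane BrC(Br)(Br)Br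
Why: The Appel reaction converts the primary allylic alcohol into the bromide under neutral conditions without touching the vinyl iodide or its geometry.

Step 3
Reactants: 5 pent-4-yn-1-ol
Product: 7 (E)-5-iodo-4-methylpent-4-en-1-ol, via alkenylalane 6 (not isolated)
Conditions: AlMe3 (3 equiv), (C5H5)2ZrCl2 (25 mol%), CH2Cl2, 0 °C → rt; then I2, THF, −30 → 0 °C
Reagents that add atoms: trimethylaluminium C[Al](C)C; iodine II
Why: Zirconium-catalysed carboalumination (Negishi) adds methyl and aluminium syn across the terminal alkyne with methyl on the internal carbon, and iodinolysis with retention should give the (E)-vinyl iodide that later fixes the enol ether geometry.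

Step 4
Reactants: 7 (E)-5-iodo-4-methylpent-4-en-1-ol
Product: 8 (E)-5-iodo-4-methylpent-4-enal
Conditions: Dess–Martin periodinane, NaHCO3, CH2Cl2, rt
Reagents that add atoms: none
Why: Dess–Martin oxidation of the primary alcohol stops at the aldehyde and leaves the vinyl iodide untouched.

Step 5
Reactants: 8 (E)-5-iodo-4-methylpent-4-enal; 9 ethynyltrimethylsilane
Product: 11 (E)-7-iodo-6-methyl-1-(trimethylsilyl)hept-6-en-1-yn-3-ol (racemic), via lithium (trimethylsilyl)acetylide 10 (not isolated)
Conditions: n-BuLi, THF, −78 °C; then 8, −78 → 0 °C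
Reagents that add atoms: none
Why: 1,2-Addition of the lithium acetylide to the aldehyde forms the C4–C5 bond without iodine–lithium exchange; the carbinol centre forms as a racemate, which is irrelevant because it is oxidised in the next step.

Step 6
Reactants: 11 (E)-7-iodo-6-methyl-1-(trimethylsilyl)hept-6-en-1-yn-3-ol
Product: 12 (E)-7-iodo-6-methyl-1-(trimethylsilyl)hept-6-en-1-yn-3-one
Conditions: Dess–Martin periodinane, NaHCO3, CH2Cl2, rt
Reagents that add atoms: none
Why: Dess–Martin oxidation of the propargylic alcohol should give the ynone and removes the stereocentre.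

Step 7
Reactants: 12 (E)-7-iodo-6-methyl-1-(trimethylsilyl)hept-6-en-1-yn-3-one
Product: 13 2-[(3E)-4-iodo-3-methylbut-3-en-1-yl]-2-[(trimethylsilyl)ethynyl]-1,3-dioxolane
Conditions: (TMSOCH2)2, TMSOTf (5 mol%), CH2Cl2, −78 → −20 °C
Reagents that add atoms: 1,2-bis(trimethylsilyloxy)ethane C[Si](C)(C)OCCO[Si](C)(C)C
Why: Ketalisation under Noyori conditions works on ynones at low temperature and avoids conjugate addition of the diol; the ketal must be in place before the acid-sensitive enol ether is made.

Step 8
Reactants: 13 2-[(3E)-4-iodo-3-methylbut-3-en-1-yl]-2-[(trimethylsilyl)ethynyl]-1,3-dioxolane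
Product: 16 triisopropyl{[(1E)-2-methyl-4-{2-[(trimethylsilyl)ethynyl]-1,3-dioxolan-2-yl}but-1-en-1-yl]oxy}silane, via alkenyllithium 14 (not isolated), via lithium enolate 15 (not isolated)
Conditions: t-BuLi (2.1 equiv), Et2O, −78 °C; t-BuOOLi (from t-BuOOH, n-BuLi), THF, −78 °C; TIPSOTf, −78 → 0 °C
Reagents that add atoms: lithium tert-butyl peroxide CC(C)(C)OO[Li]; triisopropylsilyl trifluoromethanesulfonate CC(C)[Si](OS(=O)(=O)C(F)(F)F)(C(C)C)C(C)C
Why: Iodine–lithium exchange, electrophilic oxygenation of the alkenyllithium by the lithium peroxide (oxenoid oxidation) and O-silylation of the resulting aldehyde enolate all proceed with retention at the sp2 carbon, so the (E)-vinyl iodide should become the single (E)-enol ether (oxygen cis to methyl), which base-mediated silylation of the aldehyde could not guarantee.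

Step 9
Reactants: 16 triisopropyl{[(1E)-2-methyl-4-{2-[(trimethylsilyl)ethynyl]-1,3-dioxolan-2-yl}but-1-en-1-yl]oxy}silane
Product: 17 {[(1E)-4-(2-ethynyl-1,3-dioxolan-2-yl)-2-methylbut-1-en-1-yl]oxy}triisopropylsilane
Conditions: K2CO3, MeOH, rt
Reagents that add atoms: none
Why: Base-mediated methanolysis cleaves only the alkynyl C–Si bond, since the hindered triisopropylsilyl enol ether and the ketal are stable to mild base.

Step 10
Reactants: 17 {[(1E)-4-(2-ethynyl-1,3-dioxolan-2-yl)-2-methylbut-1-en-1-yl]oxy}triisopropylsilane; 4 (Z)-3-bromo-1-iodo-2-methylprop-1-ene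
Product: 18 {[(1E)-4-{2-[(4Z)-5-iodo-4-methylpent-4-en-1-yn-1-yl]-1,3-dioxolan-2-yl}-2-methylbut-1-en-1-yl]oxy}triisopropylsilane
Conditions: CuI (20 mol%), NaI (20 mol%), Cs2CO3, DMF, rt
Reagents that add atoms: none
Why: Copper-mediated allylation of the terminal alkyne (copper acetylide, SN2 at the allylic bromide) should give the skipped enyne with the (Z)-iodide intact, SN2' attack at the iodine-bearing carbon being disfavoured, and it avoids any lithiated iodoenyne.

Step 11
Reactants: 18 {[(1E)-4-{2-[(4Z)-5-iodo-4-methylpent-4-en-1-yn-1-yl]-1,3-dioxolan-2-yl}-2-methylbut-1-en-1-yl]oxy}triisopropylsilane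
Product: 19 (6E,7S)-6-[(3Z)-4-iodo-3-methylbut-3-en-1-ylidene]-7-methyl-1,4-dioxaspiro[4.4]nonane-7-carbaldehyde
Conditions: DTBM-SEGPHOS(AuCl)2 (3 mol%, enantiomer chosen for the configuration of 19), AgSbF6 (6 mol%, AgCl filtered off), H2O (2 equiv), CH2Cl2, −20 °C → rt
Reagents that add atoms: none
Why: The cationic complex of monovalent gold binds the C5≡C6 alkyne and C1 of the enol ether adds to C5 anti to gold; water then desilylates the silyloxocarbenium ion to the aldehyde and the vinylgold is protodeaurated with retention, which leaves C7 cis to C1 on the exocyclic alkene. The closest known reaction type is the gold- or palladium-catalysed enantioselective 5-exo-dig carbocyclisation of silyloxy-1,6-enynes (Conia-ene type), applied here to an aldehyde-derived enol ether. The cyclopentane (C1–C5) closes in the 5-exo-dig mode, favoured over 6-endo attack at C6 by the three-atom C2–C4 tether and the Thorpe–Ingold effect of the ketal. The quaternary stereocentre C1 is set by the chiral bisphosphine, which selects the enol ether face presented to the gold-bound alkyne, and the single (E) geometry of the enol ether makes that selection unambiguous. The step needs enantioface selectivity, exo regioselectivity and tolerance of the vinyl iodide, secured respectively by the ligand with the defined enol ether geometry, by the tether, and by the silver-free preformed catalyst.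

Step 12
Reactants: 19 (6E,7S)-6-[(3Z)-4-iodo-3-methylbut-3-en-1-ylidene]-7-methyl-1,4-dioxaspiro[4.4]nonane-7-carbaldehyde
Product: 20 (1S,10R)-4,4-ethylenedioxy-1β,8-dimethylhydroazulena-5,8-dien-10α-ol
Conditions: CrCl2 (6 equiv), NiCl2 (2 mol%), DMSO, rt, high dilution
Reagents that add atoms: none
Why: In the Nozaki–Hiyama–Kishi reaction the alkenylchromium species formed from the (Z)-vinyl iodide adds to the neopentyl aldehyde and closes the seven-membered ring, the cis relation of C7 and C1 on C5=C6 holding the ends together; the C10 carbinol is expected as 10α because the chromium-bound oxygen should sit anti to the C1 methyl, next to the flat sp2 C5, in a boat-like transition state.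

Step 13
Reactants: 20 (1S,10R)-4,4-ethylenedioxy-1β,8-dimethylhydroazulena-5,8-dien-10α-ol
Product: 21 8α,9α-epoxy-4,4-ethylenedioxy-1β,8β-dimethylhydroazulen-5-en-10α-ol
Conditions: VO(acac)2 (5 mol%), t-BuOOH (1.2 equiv), CH2Cl2, 0 °C
Reagents that add atoms: tert-butyl hydroperoxide CC(C)(C)OO
Why: Vanadium-catalysed hydroxyl-directed epoxidation delivers oxygen to the allylic C8=C9 alkene from the face of the C10 hydroxyl, so the 8α,9α-epoxide syn to 10α-OH should form while the homoallylic C5=C6 alkene reacts much more slowly.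

Step 14
Reactants: 21 8α,9α-epoxy-4,4-ethylenedioxy-1β,8β-dimethylhydroazulen-5-en-10α-ol
Product: 23 8α,9α-epoxy-4,4-ethylenedioxy-1β,8β-dimethyl-5α-H-hydroazulane-6α,10α-diol, via C6 alkylborane 22 (not isolated)
Conditions: BH3·THF (4 equiv), THF, 0 °C → rt; then NaOH, H2O2, 0 °C
Reagents that add atoms: hydrogen peroxide OO
Why: In this hydroboration–oxidation borane should add syn across the trisubstituted C5=C6 alkene with boron on the less substituted C6, from the α-face opposite the C1 methyl (the face that also carries the C10 alkoxyborane formed in situ), and oxidation with retention then gives 5α-H and 6α-OH and thus the trans ring fusion.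

Step 15
Reactants: 23 8α,9α-epoxy-4,4-ethylenedioxy-1β,8β-dimethyl-5α-H-hydroazulane-6α,10α-diol
Product: 24 8α,9α-epoxy-6α,10α-dihydroxy-1β,8β-dimethyl-5α-H-hydroazulan-4-one
Conditions: PPTS (cat.), acetone/H2O, 45 °C
Reagents that add atoms: water O
Why: Acid-catalysed hydrolysis of the dioxolane with pyridinium tosylate in wet acetone should be mild enough to spare the oxirane and to avoid dehydration of the β-hydroxy ketone or epimerisation at C5.

Step 16
Reactants: 24 8α,9α-epoxy-6α,10α-dihydroxy-1β,8β-dimethyl-5α-H-hydroazulan-4-one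
Product: 25 8α,9α-epoxy-4α-isopropyl-1β,8β-dimethyl-5α-H-hydroazulane-4β,6α,10α-triol
Conditions: i-PrMgCl (6 equiv), CeCl3 (6 equiv), THF, −78 → −40 °C
Reagents that add atoms: isopropylmagnesium chloride CC(C)[Mg]Cl
Why: The organocerium 1,2-addition suppresses enolisation, reduction and retro-aldol cleavage, and the nucleophile should approach the cyclopentanone from the α-face, anti to the vicinal C5–C6 bond and to the C1 methyl, giving the 4β tertiary alcohol.

Step 17
Reactants: 25 8α,9α-epoxy-4α-isopropyl-1β,8β-dimethyl-5α-H-hydroazulane-4β,6α,10α-triol; 26 angelic acid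
Product: 28 target, via angelic 2,4,6-trichlorobenzoic anhydride 27 (not isolated)
Conditions: 2,4,6-trichlorobenzoyl chloride, Et3N, toluene, rt; then 25, toluene, 80 °C
Reagents that add atoms: none
Why: Yamaguchi-type esterification through the mixed anhydride should acylate the only unhindered secondary hydroxyl (C6, whereas C10–OH is neopentylic and flanked by the oxirane and C4–OH is tertiary) without isomerising the (Z)-angelate to the tiglate.

**Compound list**

1 | prop-2-yn-1-ol | C#CCO | starting material
2 | (Z)-alkenylmagnesium alkoxide from carbomagnesiation of 1 | Br[Mg]/C=C(/C)CO[Mg]Br | intermediate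
3 | (Z)-3-iodo-2-methylprop-2-en-1-ol | I/C=C(/C)CO | intermediate
4 | (Z)-3-bromo-1-iodo-2-methylprop-1-ene | I/C=C(/C)CBr | intermediate
5 | pent-4-yn-1-ol | C#CCCCO | starting material
6 | (E)-alkenylalane from carboalumination of 5 | C[Al](C)/C=C(\C)CCCO[Al](C)C | intermediate
7 | (E)-5-iodo-4-methylpent-4-en-1-ol | I/C=C(\C)CCCO | intermediate
8 | (E)-5-iodo-4-methylpent-4-enal | I/C=C(\C)CCC=O | intermediate
9 | ethynyltrimethylsilane | C#C[Si](C)(C)C | starting material
10 | lithium (trimethylsilyl)acetylide | [Li]C#C[Si](C)(C)C | intermediate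
11 | (E)-7-iodo-6-methyl-1-(trimethylsilyl)hept-6-en-1-yn-3-ol (racemic) | I/C=C(\C)CCC(O)C#C[Si](C)(C)C | intermediate
12 | (E)-7-iodo-6-methyl-1-(trimethylsilyl)hept-6-en-1-yn-3-one | I/C=C(\C)CCC(=O)C#C[Si](C)(C)C | intermediate
13 | 2-[(3E)-4-iodo-3-methylbut-3-en-1-yl]-2-[(trimethylsilyl)ethynyl]-1,3-dioxolane | I/C=C(\C)CCC1(OCCO1)C#C[Si](C)(C)C | intermediate
14 | (E)-alkenyllithium from 13 | [Li]/C=C(\C)CCC1(OCCO1)C#C[Si](C)(C)C | intermediate
15 | (E)-lithium enolate from 14 | [Li]O/C=C(\C)CCC1(OCCO1)C#C[Si](C)(C)C | intermediate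
16 | triisopropyl{[(1E)-2-methyl-4-{2-[(trimethylsilyl)ethynyl]-1,3-dioxolan-2-yl}but-1-en-1-yl]oxy}silane | CC(C)[Si](O/C=C(\C)CCC1(OCCO1)C#C[Si](C)(C)C)(C(C)C)C(C)C | intermediate
17 | {[(1E)-4-(2-ethynyl-1,3-dioxolan-2-yl)-2-methylbut-1-en-1-yl]oxy}triisopropylsilane | CC(C)[Si](O/C=C(\C)CCC1(OCCO1)C#C)(C(C)C)C(C)C | intermediate
18 | (E)-triisopropylsilyl enol ether of 2-methyl-4-{2-[(4Z)-5-iodo-4-methylpent-4-en-1-yn-1-yl]-1,3-dioxolan-2-yl}butanal | CC(C)[Si](O/C=C(\C)CCC1(OCCO1)C#CC/C(C)=C\I)(C(C)C)C(C)C | intermediate
19 | (6E,7S)-6-[(3Z)-4-iodo-3-methylbut-3-en-1-ylidene]-7-methyl-1,4-dioxaspiro[4.4]nonane-7-carbaldehyde | O=C[C@@]1(C)CCC2(OCCO2)/C1=C/C/C(C)=C\I | intermediate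
20 | (1S,10R)-4,4-ethylenedioxy-1β,8-dimethylhydroazulena-5,8-dien-10α-ol | CC1=C[C@@H](O)[C@@]2(C)CCC3(OCCO3)C2=CC1 | intermediate
21 | 8α,9α-epoxy-4,4-ethylenedioxy-1β,8β-dimethylhydroazulen-5-en-10α-ol | C1[C@@]2(C)O[C@H]2[C@@H](O)[C@@]2(C)CCC3(OCCO3)C2=C1 | intermediate
22 | C6 alkylborane of 21 (5α-H, 6α-boryl, C10 alkoxyborane) | B[C@H]1C[C@@]2(C)O[C@H]2[C@@H](OB)[C@@]2(C)CCC3(OCCO3)[C@H]12 | intermediate
23 | 8α,9α-epoxy-4,4-ethylenedioxy-1β,8β-dimethyl-5α-H-hydroazulane-6α,10α-diol | O[C@H]1C[C@@]2(C)O[C@H]2[C@@H](O)[C@@]2(C)CCC3(OCCO3)[C@H]12 | intermediate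
24 | 8α,9α-epoxy-6α,10α-dihydroxy-1β,8β-dimethyl-5α-H-hydroazulan-4-one | O[C@H]1C[C@@]2(C)O[C@H]2[C@@H](O)[C@@]2(C)CCC(=O)[C@H]12 | intermediate
25 | 8α,9α-epoxy-4α-isopropyl-1β,8β-dimethyl-5α-H-hydroazulane-4β,6α,10α-triol | O[C@H]1C[C@@]2(C)O[C@H]2[C@@H](O)[C@@]2(C)CC[C@@](O)(C(C)C)[C@H]12 | intermediate
26 | angelic acid, (Z)-2-methylbut-2-enoic acid | C/C=C(/C)C(=O)O | starting material
27 | angelic 2,4,6-trichlorobenzoic anhydride | C/C=C(/C)C(=O)OC(=O)c1c(Cl)cc(Cl)cc1Cl | intermediate
28 | 6α-angelate of 25 | C/C=C(/C)C(=O)O[C@H]1C[C@@]2(C)O[C@H]2[C@@H](O)[C@@]2(C)CC[C@@](O)(C(C)C)[C@H]12 | target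

**Step count and risks**

Total step count: 17. Longest linear sequence: 15 steps (steps 3 to 17, from pent-4-yn-1-ol).

Steps most likely to fail:

Step 11. What may go wrong: weak enantioface discrimination at C1, competing 6-endo closure or alkoxy migration of the propargylic ketal on the gold-bound alkyne, or hydrolysis of the enol ether before it cyclises. The fallback sets out from 18 and comes back at 19. The silyl group is removed with buffered fluoride (TBAF, AcOH, THF, 0 °C) to give the free aldehyde 2-methyl-4-{2-[(4Z)-5-iodo-4-methylpent-4-en-1-yn-1-yl]-1,3-dioxolan-2-yl}butanal F1. F1 is then cyclised by cooperative enamine–metal catalysis: a chiral primary amine (9-amino-9-deoxy-epi-quinine with an acid co-catalyst) together with (Ph3P)AuNTf2 or [Cu(MeCN)4]PF6/PPh3. The enamine of the α-branched aldehyde attacks the metal-bound alkyne in the same 5-exo-dig sense, and because the enamine isomers interconvert no enol geometry has to be fixed.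

Step 14. What may go wrong: borane adding from the methyl-bearing β-face because the α-face is crowded by the C10 oxygen and the oxirane, which would give the cis-fused 5β-H, 6β-OH series, or reductive opening of the oxirane. The fallback sets out from 21 and comes back at 24. A second vanadium-directed epoxidation (VO(acac)2, excess t-BuOOH, longer time) uses the 10α-hydroxyl to deliver oxygen to the homoallylic C5=C6 alkene from the α-face, giving the 5α,6α:8α,9α-diepoxide ketal F2. Hydrolysis of the ketal (PPTS, wet acetone) gives the α,β-epoxy ketone F3. SmI2 (THF/MeOH, −90 °C) then cleaves only the C5–O bond of the epoxy ketone, so the 6α-oxygen and the isolated oxirane remain, and protonation of the samarium enolate at C5 should give 24.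

Step 12. What may go wrong: addition to the aldehyde face that puts the C10 oxygen syn to the C1 methyl (10β), after which the directed epoxidation would also go to the wrong face; slow closure with simple reduction of the iodide is the second failure mode. The fallback sets out from 19 and comes back at 20. The closure is run as in step 12, and the 10β-alcohol 4,4-ethylenedioxy-1β,8-dimethylhydroazulena-5,8-dien-10β-ol F4 is inverted by a Mitsunobu reaction (4-nitrobenzoic acid, PPh3, DIAD, THF). This gives the 10α 4-nitrobenzoate F5, which is methanolysed (K2CO3, MeOH) to 20.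

Further compounds

F1 | step 11 | 2-methyl-4-{2-[(4Z)-5-iodo-4-methylpent-4-en-1-yn-1-yl]-1,3-dioxolan-2-yl}butanal (racemic) | O=CC(C)CCC1(OCCO1)C#CC/C(C)=C\I
F2 | step 14 | 5α,6α:8α,9α-diepoxy-4,4-ethylenedioxy-1β,8β-dimethylhydroazulan-10α-ol | O1[C@H]2C[C@@]3(C)O[C@H]3[C@@H](O)[C@@]3(C)CCC4(OCCO4)[C@]123
F3 | step 14 | 5α,6α:8α,9α-diepoxy-10α-hydroxy-1β,8β-dimethylhydroazulan-4-one | O1[C@H]2C[C@@]3(C)O[C@H]3[C@@H](O)[C@@]3(C)CCC(=O)[C@]123
F4 | step 12 | 4,4-ethylenedioxy-1β,8-dimethylhydroazulena-5,8-dien-10β-ol | CC1=C[C@H](O)[C@@]2(C)CCC3(OCCO3)C2=CC1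
F5 | step 12 | 4,4-ethylenedioxy-1β,8-dimethylhydroazulena-5,8-dien-10α-yl 4-nitrobenzoate | CC1=C[C@@H](OC(=O)c2ccc(cc2)[N+](=O)[O-])[C@@]2(C)CCC3(OCCO3)C2=CC1
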